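The four-membered ring (Ca carries the alkenyl arm, Cb is CH2, Cc is CMe2, Cd carries the 3-oxobutyl arm) contains an isobutylene unit, Cb–Cc. The chain alkene carbon–Ca–Cd–CH2–CH2–ketone carbon is a cyclohexenone ring with one bond missing. The route therefore rests on disconnecting Ca–Cb and Cd–Cc. One enantioselective [2+2] photocycloaddition closes the cyclobutane, places CMe2 beside Cd and fixes Cd absolutely. Its precursor is simply commercial cyclohex-2-en-1-one 1 and isobutylene 2. C-Methylation and oxidative scission of the six-membered ring then release both arms, base inverts Ca to trans, and the chain, methylene and linoleate are added conventionally.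

Key step: step 1

Assumption: the catalyst is the oxazaborolidine condensed from α,α-bis(3,5-dimethylphenyl)prolinol and 2,4,6-trifluorophenylboronic acid, activated in situ with AlBr3. Both prolinol antipodes are commercial, and the one that leaves open the enone face that is Re at C3 is used, which makes Cd (R).
Atom key for the bicycles: C1 = Ca, C2 = carbonyl carbon (later the alkene carbon), C3 = α' carbon (later the ketone carbon), C6 = Cd, C7 = Cc, C8 = Cb.

Step 1
Reactants: 1 cyclohex-2-en-1-one; 2 2-methylpropene (isobutylene)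
Product: 4 (1R,6R)-7,7-dimethylbicyclo[4.2.0]octan-2-one (cis-fused), via trans-fused C1 epimer 3 (not isolated)
Conditions: oxazaborolidine (50 mol%), AlBr3 (50 mol%), 2 (excess, condensed in), CH2Cl2, −75 °C, hν (366 nm); then basic Al2O3, CH2Cl2, rt
Reagents that add atoms: none
Why: Coordination of the enone oxygen to boron of the AlBr3-activated oxazaborolidine shifts the strong ππ* absorption to longer wavelength, so at 366 nm the chiral complex is excited in preference to free 1, and after intersystem crossing the triplet enone adds to 2 stepwise through a triplet 1,4-diradical. The closest known reaction type is the chiral-Lewis-acid-catalysed intermolecular enone–alkene [2+2] photocycloaddition, which is established for cyclic enones with 1,1-disubstituted alkenes. The four-membered ring is closed in cycloaddition mode: one of the bonds Ca–Cb and Cd–Cc forms intermolecularly, and spin inversion followed by radical recombination of the 1,4-diradical makes the other. Cd is controlled by the catalyst, whose aryl group covers the Si face of the bound enone so that Cc bonds to the Re face of C3, whereas Ca is controlled first by the ring closure and finally by strain, since basic alumina epimerises any trans-fused ketone 3 at its acidic C1–H into the more stable cis-fused 4 without touching Cd. The step needs head-to-tail regiochemistry, one enone face and a negligible racemic background; the first comes from matching the electron-rich alkene (nucleophilic CH2 terminus) with the reversed polarity of the excited enone (electron-rich β-carbon), which puts CH2 on Ca and CMe2 on Cd, the second from two-point binding of the unsubstituted enone (B–O bond plus α-C–H···O contact), and the third from the long wavelength, the low temperature and the high catalyst loading.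

Step 2
Reactants: 4 (1R,6R)-7,7-dimethylbicyclo[4.2.0]octan-2-one
Product: 6 (1R,6R)-3,7,7-trimethylbicyclo[4.2.0]octan-2-one (both C3 epimers used together), via lithium enolate 5 (not isolated)
Conditions: LDA, THF, −78 °C; MeI, −78 → 0 °C
Reagents that add atoms: iodomethane, CI
Why: Kinetic enolate alkylation: the hindered amide base removes a proton from the accessible C3 methylene rather than the tertiary ring-fusion C1–H, and SN2 methylation of enolate 5 installs the future ketone methyl group, the new C3 centre being irrelevant because it becomes sp2 in step 3.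

Step 3
Reactants: 6 (1R,6R)-3,7,7-trimethylbicyclo[4.2.0]octan-2-one
Product: 7 trimethyl{[(1R,6R)-3,7,7-trimethylbicyclo[4.2.0]oct-2-en-2-yl]oxy}silane
Conditions: TMSOTf, Et3N, CH2Cl2, 0 °C → rt; used crude
Reagents that add atoms: trimethylsilyl trifluoromethanesulfonate, C[Si](C)(C)OS(=O)(=O)C(F)(F)F
Why: Soft enolisation and O-silylation under equilibrating conditions (thermodynamic silyl enol ether formation) should favour the C2=C3 isomer, because the alternative C1=C2 double bond would place an sp2 carbon of the cyclobutane at the ring fusion and raise the strain, while reversible enolisation at C1 can only return the more stable cis ring fusion.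

Step 4
Reactants: 7 trimethyl{[(1R,6R)-3,7,7-trimethylbicyclo[4.2.0]oct-2-en-2-yl]oxy}silane
Product: 9 (1R,2R)-3,3-dimethyl-2-(3-oxobutyl)cyclobutane-1-carboxylic acid (cis), via trimethylsilyl ester 8 (not isolated)
Conditions: O3, CH2Cl2, −78 °C; Me2S, −78 °C → rt; H2O work-up
Reagents that add atoms: ozone, [O-][O+]=O
Why: Ozonolysis (Criegee mechanism) of the electron-rich tetrasubstituted enol ether cuts C2–C3, the one surplus bond of the six-membered ring, turning C3 into the methyl ketone and C2 into silyl ester 8 that hydrolyses on work-up, with Ca and Cd untouched so that the cis relationship is carried over.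

Step 5
Reactants: 9 (1R,2R)-3,3-dimethyl-2-(3-oxobutyl)cyclobutane-1-carboxylic acid
Product: 11 (1R,2R)-N-methoxy-N,3,3-trimethyl-2-(3-oxobutyl)cyclobutane-1-carboxamide, via acyl imidazole 10 (not isolated)
Conditions: CDI, CH2Cl2, rt; MeNH(OMe)·HCl, rt
Reagents that add atoms: N,O-dimethylhydroxylamine hydrochloride, CNOC.Cl
Why: Amide coupling through the acyl imidazole (carbonyldiimidazole activation) converts the acid into the Weinreb amide under nearly neutral conditions that leave the methyl ketone and both stereocentres alone.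

Step 6
Reactants: 11 (1R,2R)-N-methoxy-N,3,3-trimethyl-2-(3-oxobutyl)cyclobutane-1-carboxamide
Product: 12 (1R,2R)-N-methoxy-N,3,3-trimethyl-2-[2-(2-methyl-1,3-dioxolan-2-yl)ethyl]cyclobutane-1-carboxamide
Conditions: HOCH2CH2OH, PPTS (cat.), toluene, reflux, Dean–Stark
Reagents that add atoms: ethylene glycol, OCCO
Why: Acid-catalysed ketalisation with azeotropic water removal masks the unhindered methyl ketone before any basic or nucleophilic step, which prevents Grignard attack there and an intramolecular Claisen-type closure of the arm's α-carbon onto the acyl group at Ca to a five-membered ring.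

Step 7
Reactants: 12 (1R,2R)-N-methoxy-N,3,3-trimethyl-2-[2-(2-methyl-1,3-dioxolan-2-yl)ethyl]cyclobutane-1-carboxamide; 13 (3-bromopropoxy)(tert-butyl)dimethylsilane
Product: 15 4-[(tert-butyldimethylsilyl)oxy]-1-{(1R,2R)-3,3-dimethyl-2-[2-(2-methyl-1,3-dioxolan-2-yl)ethyl]cyclobutyl}butan-1-one (cis), via Grignard reagent 14 (not isolated)
Conditions: 13, Mg, THF, rt → 40 °C; then 12, THF, 0 °C; aq. NH4Cl
Reagents that add atoms: none
Why: Weinreb ketone synthesis: the N-methoxy-N-methyl amide accepts only one equivalent of the primary alkyl Grignard reagent 14 because chelation holds back release of the carbonyl group until the quench, and any partial epimerisation at Ca is harmless because step 8 equilibrates this centre.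

Step 8
Reactants: 15 cis ketone
Product: 16 4-[(tert-butyldimethylsilyl)oxy]-1-{(1S,2R)-3,3-dimethyl-2-[2-(2-methyl-1,3-dioxolan-2-yl)ethyl]cyclobutyl}butan-1-one (trans)
Conditions: NaOMe (0.3 equiv), MeOH, rt → 40 °C; residual 15 separated and resubmitted
Reagents that add atoms: none
Why: Base-catalysed epimerisation through the enolate puts Ca under thermodynamic control, and the trans-1,2-disubstituted cyclobutane is favoured because it relieves the eclipsing contact between the acyl group and the arm on Cd, while Cd carries no acidic hydrogen and stays as the fixed reference centre.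

Step 9
Reactants: 16 trans ketone
Product: 17 tert-butyl[(4-{(1S,2R)-3,3-dimethyl-2-[2-(2-methyl-1,3-dioxolan-2-yl)ethyl]cyclobutyl}pent-4-en-1-yl)oxy]dimethylsilane
Conditions: Ph3PCH3Br, KOtBu, THF, 0 °C → rt
Reagents that add atoms: methyltriphenylphosphonium bromide, C[P+](c1ccccc1)(c1ccccc1)c1ccccc1.[Br-]
Why: Wittig methylenation with the small unstabilised ylide converts the only free ketone into the 1,1-disubstituted alkene, and any competing enolisation merely returns the already favoured trans ketone, so the Ca configuration is kept.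

Step 10
Reactants: 17 silyl ether ketal
Product: 18 4-[(1R,4S)-4-(5-hydroxypent-1-en-2-yl)-2,2-dimethylcyclobutyl]butan-2-one
Conditions: CSA (0.2 equiv), MeOH/H2O 9:1, 0 °C → rt
Reagents that add atoms: water, O
Why: Brønsted-acid solvolysis removes both acid-labile groups in one operation (methanolysis of the primary silyl ether and hydrolysis of the dioxolane), both being much faster at this low acidity than protonation of the 1,1-disubstituted alkene, and it spares the later linoleate any acid or fluoride.

Step 11
Reactants: 18 4-[(1R,4S)-4-(5-hydroxypent-1-en-2-yl)-2,2-dimethylcyclobutyl]butan-2-one; 19 linoleic acid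
Product: 20 4-[(1S,2R)-3,3-dimethyl-2-(3-oxobutyl)cyclobutyl]pent-4-en-1-yl (9Z,12Z)-octadeca-9,12-dienoate (IN0146)
Conditions: DCC, DMAP (cat.), CH2Cl2, 0 °C → rt
Reagents that add atoms: none
Why: Steglich esterification acylates the unhindered primary alcohol under neutral conditions at or below room temperature, which leaves the methyl ketone, the exocyclic alkene and the skipped (Z,Z)-diene of linoleic acid unchanged.

Compound list
1 | cyclohex-2-en-1-one | O=C1C=CCCC1 | starting material
2 | 2-methylpropene (isobutylene) | C=C(C)C | starting material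
3 | (1S,6R)-7,7-dimethylbicyclo[4.2.0]octan-2-one (trans-fused) | O=C2[C@H]1CC(C)(C)[C@@H]1CCC2 | intermediate
4 | (1R,6R)-7,7-dimethylbicyclo[4.2.0]octan-2-one (cis-fused) | O=C2[C@@H]1CC(C)(C)[C@@H]1CCC2 | intermediate
5 | lithium (1R,6R)-7,7-dimethylbicyclo[4.2.0]oct-2-en-2-olate | CC1(C)C[C@@H]2[C@H]1CCC=C2O[Li] | intermediate
6 | (1R,6R)-3,7,7-trimethylbicyclo[4.2.0]octan-2-one (C3 epimers) | O=C2[C@@H]1CC(C)(C)[C@@H]1CCC2C | intermediate
7 | trimethyl{[(1R,6R)-3,7,7-trimethylbicyclo[4.2.0]oct-2-en-2-yl]oxy}silane | CC1(C)C[C@@H]2[C@H]1CCC(C)=C2O[Si](C)(C)C | intermediate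
8 | trimethylsilyl (1R,2R)-3,3-dimethyl-2-(3-oxobutyl)cyclobutane-1-carboxylate | C[Si](C)(C)OC(=O)[C@@H]1CC(C)(C)[C@@H]1CCC(C)=O | intermediate
9 | (1R,2R)-3,3-dimethyl-2-(3-oxobutyl)cyclobutane-1-carboxylic acid | OC(=O)[C@@H]1CC(C)(C)[C@@H]1CCC(C)=O | intermediate
10 | 4-[(1R,4R)-4-(imidazole-1-carbonyl)-2,2-dimethylcyclobutyl]butan-2-one | O=C(n2ccnc2)[C@@H]1CC(C)(C)[C@@H]1CCC(C)=O | intermediate
11 | (1R,2R)-N-methoxy-N,3,3-trimethyl-2-(3-oxobutyl)cyclobutane-1-carboxamide | CON(C)C(=O)[C@@H]1CC(C)(C)[C@@H]1CCC(C)=O | intermediate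
12 | (1R,2R)-N-methoxy-N,3,3-trimethyl-2-[2-(2-methyl-1,3-dioxolan-2-yl)ethyl]cyclobutane-1-carboxamide | CON(C)C(=O)[C@@H]1CC(C)(C)[C@@H]1CCC2(C)OCCO2 | intermediate
13 | (3-bromopropoxy)(tert-butyl)dimethylsilane | CC(C)(C)[Si](C)(C)OCCCBr | starting material
14 | {3-[(tert-butyldimethylsilyl)oxy]propyl}magnesium bromide | CC(C)(C)[Si](C)(C)OCCC[Mg]Br | intermediate
15 | 4-[(tert-butyldimethylsilyl)oxy]-1-{(1R,2R)-3,3-dimethyl-2-[2-(2-methyl-1,3-dioxolan-2-yl)ethyl]cyclobutyl}butan-1-one | CC(C)(C)[Si](C)(C)OCCCC(=O)[C@@H]1CC(C)(C)[C@@H]1CCC2(C)OCCO2 | intermediate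
16 | 4-[(tert-butyldimethylsilyl)oxy]-1-{(1S,2R)-3,3-dimethyl-2-[2-(2-methyl-1,3-dioxolan-2-yl)ethyl]cyclobutyl}butan-1-one | CC(C)(C)[Si](C)(C)OCCCC(=O)[C@H]1CC(C)(C)[C@@H]1CCC2(C)OCCO2 | intermediate
17 | tert-butyl[(4-{(1S,2R)-3,3-dimethyl-2-[2-(2-methyl-1,3-dioxolan-2-yl)ethyl]cyclobutyl}pent-4-en-1-yl)oxy]dimethylsilane | C=C(CCCO[Si](C)(C)C(C)(C)C)[C@H]1CC(C)(C)[C@@H]1CCC2(C)OCCO2 | intermediate
18 | 4-[(1R,4S)-4-(5-hydroxypent-1-en-2-yl)-2,2-dimethylcyclobutyl]butan-2-one | C=C(CCCO)[C@H]1CC(C)(C)[C@@H]1CCC(C)=O | intermediate
19 | linoleic acid, (9Z,12Z)-octadeca-9,12-dienoic acid | OC(=O)CCCCCCC/C=C\C/C=C\CCCCC | starting material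
20 | 4-[(1S,2R)-3,3-dimethyl-2-(3-oxobutyl)cyclobutyl]pent-4-en-1-yl (9Z,12Z)-octadeca-9,12-dienoate (IN0146) | C=C(CCCOC(=O)CCCCCCC/C=C\C/C=C\CCCCC)[C@H]1CC(C)(C)[C@@H]1CCC(C)=O | target

Total step count: 11. Longest linear sequence: 11 steps (1 → 20); 13 and 19 enter as purchased.

Steps most likely to fail

Step 1. Uncomplexed enone may also absorb and add without facial bias. The strong Lewis acid may start cationic oligomerisation of isobutylene, and the head-to-tail preference may erode.
- The fallback gives up catalytic stereocontrol in favour of resolution. It sets out from 1 and 2 and comes back at 4.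
- Direct irradiation without Lewis acid (about 350 nm, excess 2, CH2Cl2, −70 °C) followed by basic Al2O3 should give racemic cis-7,7-dimethylbicyclo[4.2.0]octan-2-one F1.
- Preparative chromatography on a chiral stationary phase then removes the unwanted (1S,6S)-7,7-dimethylbicyclo[4.2.0]octan-2-one F2 and delivers 4.

Step 3. Enolisation toward the ring-fusion carbon or incomplete equilibration may erode the regioselectivity, and ozonolysis would then cut the wrong bond for part of the material.
- The fallback makes the enol ether regiospecifically from an enone instead of by enolisation. It sets out from 4, bypasses 6 and 7, and comes back at 9.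
- α-Methylenation (paraformaldehyde, N-methylanilinium trifluoroacetate, THF, reflux) can end in elimination only at the C3 methylene. It should give (1R,6R)-7,7-dimethyl-3-methylidenebicyclo[4.2.0]octan-2-one F3.
- 1,4-Hydrosilylation of this s-cis enone (Et3SiH, RhCl(PPh3)3 cat., toluene, 50 °C) places hydrogen on the methylidene carbon and silicon on oxygen. This gives triethyl{[(1R,6R)-3,7,7-trimethylbicyclo[4.2.0]oct-2-en-2-yl]oxy}silane F4.
- Ozonolysis as in step 4 then passes through triethylsilyl (1R,2R)-3,3-dimethyl-2-(3-oxobutyl)cyclobutane-1-carboxylate F5 and reaches 9.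

Step 10. Protonation of the 1,1-disubstituted alkene may compete during the double deprotection. It could lead to cycloetherification by the freed hydroxyl group, double-bond migration or cyclobutylcarbinyl ring expansion.
- The fallback removes the two groups orthogonally and keeps acid away from the free alcohol. It sets out from 17 and comes back at 20.
- TBAF in THF should give 4-{(1S,2R)-3,3-dimethyl-2-[2-(2-methyl-1,3-dioxolan-2-yl)ethyl]cyclobutyl}pent-4-en-1-ol F6.
- Steglich esterification with 19 (DCC, DMAP) gives the corresponding ketal linoleate F7.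
- PPTS in wet acetone at rt → 40 °C hydrolyses only the dioxolane and affords 20.

Further compounds
F1 | step 1 | racemic cis-7,7-dimethylbicyclo[4.2.0]octan-2-one | O=C2[C@@H]1CC(C)(C)[C@@H]1CCC2.O=C2[C@H]1CC(C)(C)[C@H]1CCC2
F2 | step 1 | (1S,6S)-7,7-dimethylbicyclo[4.2.0]octan-2-one | O=C2[C@H]1CC(C)(C)[C@H]1CCC2
F3 | step 3 | (1R,6R)-7,7-dimethyl-3-methylidenebicyclo[4.2.0]octan-2-one | O=C2[C@@H]1CC(C)(C)[C@@H]1CCC2=C
F4 | step 3 | triethyl{[(1R,6R)-3,7,7-trimethylbicyclo[4.2.0]oct-2-en-2-yl]oxy}silane | CC1(C)C[C@@H]2[C@H]1CCC(C)=C2O[Si](CC)(CC)CC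
F5 | step 3 | triethylsilyl (1R,2R)-3,3-dimethyl-2-(3-oxobutyl)cyclobutane-1-carboxylate | CC[Si](CC)(CC)OC(=O)[C@@H]1CC(C)(C)[C@@H]1CCC(C)=O
F6 | step 10 | 4-{(1S,2R)-3,3-dimethyl-2-[2-(2-methyl-1,3-dioxolan-2-yl)ethyl]cyclobutyl}pent-4-en-1-ol | C=C(CCCO)[C@H]1CC(C)(C)[C@@H]1CCC2(C)OCCO2
F7 | step 10 | 4-{(1S,2R)-3,3-dimethyl-2-[2-(2-methyl-1,3-dioxolan-2-yl)ethyl]cyclobutyl}pent-4-en-1-yl (9Z,12Z)-octadeca-9,12-dienoate | C=C(CCCOC(=O)CCCCCCC/C=C\C/C=C\CCCCC)[C@H]1CC(C)(C)[C@@H]1CCC2(C)OCCO2
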